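## Structural features

The target (14) is a biflavonoid in which a (2S)-flavanone (naringenin: benzo ring A, dihydropyranone ring C, 4-hydroxyphenyl ring B) is joined through C6 to C8'' of a flavone (apigenin: rings A', C', B'). The C6–C8'' bond is a biaryl bond between two phloroglucinol-type rings with four ortho oxygens (O5 and O7 on ring A, O7'' and the ring oxygen O1'' on ring A'), so it is the most hindered bond and a possible stereogenic axis, for which no configuration is given. The two halves are attached differently: on ring A the ring oxygen O1 (on C8a) is para to the biaryl carbon C6, whereas on ring A' the ring oxygen O1'' (on C8a'') is ortho to C8'', so 6- versus 8-attachment has to be fixed on each half separately. There is a single stereocenter, C2, with no neighbouring stereocenter; it is benzylic, bonded to O1 and β to the C4 ketone, racemizes under base by retro-oxa-Michael opening to the 2'-hydroxychalcone, and can ionize at C2–O1 under strong Lewis acid. The six free phenols and the flavanone are the fragile groups; the flavone is robust, but its C4''=O and C2''=C3'' are open to hydrides and hard nucleophiles. The real difficulty is the hindered C6–C8'' bond with the correct attachment on both rings, followed by placing a labile stereocenter in one pyranone only. The key step exploits the fact that on ring A the biaryl carbon C6 has the oxygenated carbons C5 and C7 as ortho neighbours and the O1-bearing carbon C8a para to it, which is exactly the environment of the C1 carbonyl of a 2,6-dialkoxy-1,4-benzoquinone with its C4 carbonyl para. In one sentence: ring A is born from such a quinone by 1,2-addition of a C8''-metalated flavone to the C1 carbonyl and reductive aromatization of the p-quinol, not by cross-coupling of two aryl halide/boron partners.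

## Logic of the disconnections

14 to 13. The six O–CH2 bonds on O5, O7, O4', O5'', O7'' and O4''' are cut. All phenols are released at once by neutral hydrogenolysis, which leaves C2 untouched. The gain is that phenol acidity and oxidizability are absent from every earlier step. The demand is that no base or strong acid is used once C2 exists.

13 to 11 and 12. The C2–C1' bond is cut. The forward step is an enantioselective conjugate addition of 12 to C2=C3 of ring C in 11. This removes the only stereocenter and ring B, so 11 has no carbon stereocenter. The step must be catalyst-controlled in facial sense, non-basic, and must distinguish the 2-unsubstituted pyranone (ring C) from the 2-aryl pyranone (ring C').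

11 to 9 (through 10). The O1–C2 and C2–C3 bonds of ring C are cut; C2 comes from a one-carbon amide acetal. The gain is that ring C is reduced to a methyl ketone. The demand is a single free hydroxyl on ring A, placed para to C6, so that closure can only give the 6-linked chromone.

9 to 8. The C4–C4a bond is cut. The forward step is a C-acetylation ortho to the only free phenol of 8; the two open positions of that ring are equivalent. The demand is that this ring reacts in preference to rings A' and B' and that the benzyl ethers survive.

8 to 7 to 3 and 5 (key). The C6–C8'' bond is cut and ring A is traced back to a cyclohexadienone: C6 is the carbinol carbon of 7 and C8a its carbonyl carbon, which in turn are C1 and C4 of 5. The hindered bond is thus formed to a trigonal carbonyl carbon and not by reductive elimination of two di-ortho-substituted aryl groups. The distal carbonyl of 5 becomes the one free hydroxyl, which later is O1, para to C6. One partner is simplified to a symmetric quinone with no halogen or boron, and the six oxygens of the biaryl are differentiated without extra steps. The demands are that the organometallic from 3 forms and survives beside C4''=O, that it attacks the carbonyl flanked by the two benzyloxy groups, and that 7 is reduced without touching ring C'.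

3 to 2 to 1. The C8''–I bond, then three O–benzyl bonds, are cut. Iodination must go to C8'' and not C6'', which requires O5'' to be alkylated first.

5 to 4. The carbonyl oxygen para to the hydroxyl of 4 is removed. The forward step is oxidation of a phenol with a free para position.

## Other disconnections considered

Alternative 1: The C6–C8'' bond is cut between two aromatic partners, the first plan that comes to mind. The forward step is a Suzuki–Miyaura coupling of the flavone C8''-boronate A1 with the 6-iodochromone A2 (or the corresponding iodoflavanone) to give 11. The chosen plan is preferred on three grounds. A2 needs C6 halogenation, which is regioselective only while O5–H is free, so a protect/iodinate/protect sequence is added. On palladium two di-ortho-oxygenated aryl groups must meet in transmetalation and reductive elimination, and 2,6-dialkoxyarylboron reagents are prone to protodeboronation under the base required. If the coupling is moved after C2 is set, the base opens the flavanone. The quinone route forms the bond at a trigonal carbon, needs one prefunctionalized partner only, and gives the para hydroxyl without extra steps.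

Alternative 2: The same bond is cut as a biomimetic dehydrogenative coupling. The forward step is a one-electron oxidation (iron or copper oxidant, or a laccase- or peroxidase-class enzyme) of 1 together with (2S)-naringenin A3, copying the presumed radical phenol coupling and giving 14 directly. It is the shortest plan on paper. Each monomer, however, offers C6 and C8 (and the positions ortho to the ring B hydroxyl) as radical sites, and nothing in 1 or A3 differentiates them or favours cross- over homo-coupling. The desired 6→8'' isomer would be one of at least four cross-linked constitutional isomers beside homodimers and oligomers, and the products are more easily oxidized than the monomers.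

Alternative 3: Ring A is cut through C5–C6 and built de novo by a polyketide-type Claisen cyclization, copying the chalcone-synthase ring closure. The forward step is cyclization of the diketo ester A4, whose chain hangs on C8'' through a CH2 group, by attack of the benzylic carbanion on the ester to give the 2-arylphloroglucinol A5. The chosen plan is preferred because A4 requires a C8''-acetic acid unit and chain extension over several steps, and carbocyclization competes with lactonization to a 4-hydroxy-2-pyranone. Above all, A5 carries three free hydroxyls on the new ring, so the later pyranone closure could not tell the oxygen para to the biaryl bond from the two ortho to it, which is the differentiation the quinone provides.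

Key step: step 4

Assumption: the C6–C8'' axis has no descriptor in the given structure, so it is left uncontrolled; only C2 (S) is set, and if rotation about this bond is slow, 9 to 14 would be handled as mixtures of the two rotamers.

## Route

Step 1
Reactants: 1 apigenin
Product: 2 5,7-bis(benzyloxy)-2-[4-(benzyloxy)phenyl]-4H-chromen-4-one
Conditions: BnBr (4.5 equiv), K2CO3 (6 equiv), DMF, 80 °C
Reagents that add atoms: benzyl bromide, BrCc1ccccc1
Why: Williamson etherification of all three phenols; the chelated O5''–H needs DMF and heat, and its alkylation is required because a 5-alkoxy group steers the next iodination to C8''.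

Step 2
Reactants: 2 5,7-bis(benzyloxy)-2-[4-(benzyloxy)phenyl]-4H-chromen-4-one
Product: 3 5,7-bis(benzyloxy)-2-[4-(benzyloxy)phenyl]-8-iodo-4H-chromen-4-one
Conditions: NIS (1.1 equiv), CF3CO2H (cat.), MeCN–CH2Cl2, 0 °C to rt
Reagents that add atoms: N-iodosuccinimide, O=C1CCC(=O)N1I
Why: Electrophilic aromatic iodination; with O5'' alkylated, ring A' should react at C8'' (para to O5'', flanked by one benzyloxy group only) and not at C6'' (between two benzyloxy groups), the usual outcome for 5-O-alkyl 5,7-dioxygenated flavones, while ring B' is deactivated by conjugation with the pyranone.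

Step 3
Reactants: 4 3,5-bis(benzyloxy)phenol
Product: 5 2,6-bis(benzyloxy)cyclohexa-2,5-diene-1,4-dione
Conditions: ON(SO3K)2 (2.2 equiv), KH2PO4 buffer, acetone–H2O, 0 °C to rt
Reagents that add atoms: potassium nitrosodisulfonate, [K+].[K+].[O]N(S(=O)(=O)[O-])S(=O)(=O)[O-]
Why: Teuber oxidation of a phenol with a free para position; two equivalents of the nitroxyl radical deliver oxygen to the carbon between the two benzyloxy groups, giving the p-quinone whose C1 carbonyl is flanked by them.

Step 4
Reactants: 3 5,7-bis(benzyloxy)-2-[4-(benzyloxy)phenyl]-8-iodo-4H-chromen-4-one; 5 2,6-bis(benzyloxy)cyclohexa-2,5-diene-1,4-dione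
Product: 7 5,7-bis(benzyloxy)-2-[4-(benzyloxy)phenyl]-8-[2,6-bis(benzyloxy)-1-hydroxy-4-oxocyclohexa-2,5-dien-1-yl]-4H-chromen-4-one, via arylmagnesium chloride 6 (not isolated)
Conditions: i-PrMgCl·LiCl (1.1 equiv), THF, −40 °C; then LaCl3·2LiCl (1.1 equiv), 5 (1.2 equiv), THF, −78 to −40 °C; aq NH4Cl
Reagents that add atoms: none
Why: Iodine–magnesium exchange at C8'' is accelerated by the two ortho oxygens (O7'' and O1''), and 6 should persist at low temperature because the γ-pyranone carbonyl C4''=O is a vinylogous ester further deactivated by O5'' and O7'', C2'' is blocked by ring B', and the di-ortho-substituted aryl–magnesium is slow in bimolecular self-addition. The aryl group then adds 1,2 to the C1 carbonyl of 5; the closest known reaction type is the addition of aryl organometallics to p-quinones and quinone monoketals to give p-quinols. C1 is the more electrophilic carbonyl because C4=O receives donation from both benzyloxy groups through the two enol-ether arms (a doubly vinylogous ester), while C1=O is only cross-conjugated and can chelate the metal with a flanking ether oxygen. Conjugate addition at C3/C5 is disfavoured because these are the electron-rich β-carbons of the enol ethers, and the oxophilic lanthanum salt is added to favour carbonyl addition over single-electron transfer to the quinone. Sterically the new bond is formed by attack perpendicular to the quinone plane on a trigonal carbon, so the four ortho oxygens are not forced into one plane as in a biaryl reductive elimination. No ring is closed and no stereocenter is formed, since the carbinol carbon carries two identical ring arms. The step needs chemoselectivity for the quinone over C4''=O and regioselectivity between the two quinone carbonyls, both secured by the electronic difference described. It pays in simplicity because the distal carbonyl becomes the single free hydroxyl of ring A (the later O1), para to the new bond, which fixes the 6-attachment.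

Step 5
Reactants: 7 5,7-bis(benzyloxy)-2-[4-(benzyloxy)phenyl]-8-[2,6-bis(benzyloxy)-1-hydroxy-4-oxocyclohexa-2,5-dien-1-yl]-4H-chromen-4-one
Product: 8 5,7-bis(benzyloxy)-2-[4-(benzyloxy)phenyl]-8-[2,6-bis(benzyloxy)-4-hydroxyphenyl]-4H-chromen-4-one
Conditions: Zn dust (10 equiv), AcOH–THF (1:4), 0 °C to rt
Reagents that add atoms: none
Why: Reductive aromatization of a p-quinol (a vinylogous α-hydroxy ketone): zinc transfers two electrons to the protonated dienone, hydroxide leaves from the carbinol carbon and tautomerization gives the phenol, driven by aromatization; the flavone and the benzyl ethers should be inert to Zn/AcOH at room temperature.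

Step 6
Reactants: 8 5,7-bis(benzyloxy)-2-[4-(benzyloxy)phenyl]-8-[2,6-bis(benzyloxy)-4-hydroxyphenyl]-4H-chromen-4-one
Product: 9 8-[3-acetyl-2,6-bis(benzyloxy)-4-hydroxyphenyl]-5,7-bis(benzyloxy)-2-[4-(benzyloxy)phenyl]-4H-chromen-4-one
Conditions: AcOH (1.5 equiv), (CF3CO)2O (4 equiv), CH2Cl2, 0 °C to rt; then NaHCO3, MeOH–H2O
Reagents that add atoms: acetic acid, CC(=O)O
Why: Friedel–Crafts acylation by the mixed anhydride acetyl trifluoroacetate without a Lewis acid, so the benzyl ethers should persist; the phloroglucinol-type phenol ring is far more nucleophilic than rings A' and B' (both deactivated by the pyranone), its two open positions are equivalent and both ortho to the hydroxyl, and any O-bound acyl group is removed in the bicarbonate–methanol quench.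

Step 7
Reactants: 9 8-[3-acetyl-2,6-bis(benzyloxy)-4-hydroxyphenyl]-5,7-bis(benzyloxy)-2-[4-(benzyloxy)phenyl]-4H-chromen-4-one
Product: 11 5,7-bis(benzyloxy)-6-{5,7-bis(benzyloxy)-2-[4-(benzyloxy)phenyl]-4-oxo-4H-chromen-8-yl}-4H-chromen-4-one, via enaminone 10 (not isolated)
Conditions: Me2NCH(OMe)2 (3 equiv), toluene, 100 °C; evaporate; then aq HCl (2 M), CH2Cl2, rt
Reagents that add atoms: N,N-dimethylformamide dimethyl acetal, COC(OC)N(C)C
Why: Condensation of the methyl ketone with the amide acetal gives the (E)-enaminone, and acid then promotes addition of the only free phenol to the β-carbon and loss of dimethylamine (addition–elimination, 6-endo-trig) to the chromone; because that hydroxyl is para to the biaryl carbon, the new pyranone can only be fused so that the biaryl bond sits at C6.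

Step 8
Reactants: 11 5,7-bis(benzyloxy)-6-{5,7-bis(benzyloxy)-2-[4-(benzyloxy)phenyl]-4-oxo-4H-chromen-8-yl}-4H-chromen-4-one; 12 4-(benzyloxy)phenylboronic acid
Product: 13 (2S)-5,7-bis(benzyloxy)-2-[4-(benzyloxy)phenyl]-6-{5,7-bis(benzyloxy)-2-[4-(benzyloxy)phenyl]-4-oxo-4H-chromen-8-yl}-2,3-dihydro-4H-chromen-4-one
Conditions: 12 (2 equiv), Pd(OCOCF3)2 (10 mol %), (R)-t-BuPyOx (12 mol %), NH4PF6 (30 mol %), H2O (5 equiv), ClCH2CH2Cl, 60 °C
Reagents that add atoms: none
Why: Asymmetric conjugate addition of an arylboronic acid to a chromone under cationic divalent palladium with a pyridine–oxazoline ligand: transmetalation, enantio-determining insertion of C2=C3 into the aryl–palladium bond and protonolysis of the palladium enolate by water; C2 (S) is set by the ligand, the (R) enantiomer being chosen on the model that the aryl group is delivered to the same enone face as in cyclic enones (the S descriptor, not the ligand label, is the requirement), the 2-aryl pyranone ring C' is β,β-disubstituted and should not insert, and the absence of base avoids retro-oxa-Michael racemization.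

Step 9
Reactants: 13 (2S)-5,7-bis(benzyloxy)-2-[4-(benzyloxy)phenyl]-6-{5,7-bis(benzyloxy)-2-[4-(benzyloxy)phenyl]-4-oxo-4H-chromen-8-yl}-2,3-dihydro-4H-chromen-4-one
Product: 14 (2S)-5,7-dihydroxy-2-(4-hydroxyphenyl)-6-[5,7-dihydroxy-2-(4-hydroxyphenyl)-4-oxo-4H-chromen-8-yl]-2,3-dihydro-4H-chromen-4-one
Conditions: H2 (1 atm), Pd/C (10 wt %), EtOAc–MeOH (1:1), rt
Reagents that add atoms: none
Why: Heterogeneous hydrogenolysis of six benzyl aryl ethers under neutral conditions, under which C2 cannot epimerize; the reaction is stopped after uptake of six equivalents of hydrogen to spare C2''=C3'' and the benzylic C2–O1 bond.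

## Compound list

1 | apigenin, 5,7-dihydroxy-2-(4-hydroxyphenyl)-4H-chromen-4-one | O=c1cc(-c2ccc(O)cc2)oc2cc(O)cc(O)c12 | starting material
2 | 5,7-bis(benzyloxy)-2-[4-(benzyloxy)phenyl]-4H-chromen-4-one | O=c1cc(-c2ccc(OCc3ccccc3)cc2)oc2cc(OCc3ccccc3)cc(OCc3ccccc3)c12 | intermediate
3 | 5,7-bis(benzyloxy)-2-[4-(benzyloxy)phenyl]-8-iodo-4H-chromen-4-one | O=c1cc(-c2ccc(OCc3ccccc3)cc2)oc2c(I)c(OCc3ccccc3)cc(OCc3ccccc3)c12 | intermediate
4 | 3,5-bis(benzyloxy)phenol | Oc1cc(OCc2ccccc2)cc(OCc2ccccc2)c1 | starting material
5 | 2,6-bis(benzyloxy)cyclohexa-2,5-diene-1,4-dione | O=C1C=C(OCc2ccccc2)C(=O)C(OCc2ccccc2)=C1 | intermediate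
6 | {5,7-bis(benzyloxy)-2-[4-(benzyloxy)phenyl]-4-oxo-4H-chromen-8-yl}magnesium chloride | Cl[Mg]c1c(OCc2ccccc2)cc(OCc2ccccc2)c2c(=O)cc(-c3ccc(OCc4ccccc4)cc3)oc12 | intermediate (not isolated)
7 | 5,7-bis(benzyloxy)-2-[4-(benzyloxy)phenyl]-8-[2,6-bis(benzyloxy)-1-hydroxy-4-oxocyclohexa-2,5-dien-1-yl]-4H-chromen-4-one | O=C1C=C(OCc2ccccc2)C(O)(c2c(OCc3ccccc3)cc(OCc3ccccc3)c3c(=O)cc(-c4ccc(OCc5ccccc5)cc4)oc23)C(OCc2ccccc2)=C1 | intermediate
8 | 5,7-bis(benzyloxy)-2-[4-(benzyloxy)phenyl]-8-[2,6-bis(benzyloxy)-4-hydroxyphenyl]-4H-chromen-4-one | Oc1cc(OCc2ccccc2)c(-c2c(OCc3ccccc3)cc(OCc3ccccc3)c3c(=O)cc(-c4ccc(OCc5ccccc5)cc4)oc23)c(OCc2ccccc2)c1 | intermediate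
9 | 8-[3-acetyl-2,6-bis(benzyloxy)-4-hydroxyphenyl]-5,7-bis(benzyloxy)-2-[4-(benzyloxy)phenyl]-4H-chromen-4-one | CC(=O)c1c(O)cc(OCc2ccccc2)c(-c2c(OCc3ccccc3)cc(OCc3ccccc3)c3c(=O)cc(-c4ccc(OCc5ccccc5)cc4)oc23)c1OCc1ccccc1 | intermediate
10 | 8-{2,6-bis(benzyloxy)-3-[(2E)-3-(dimethylamino)prop-2-enoyl]-4-hydroxyphenyl}-5,7-bis(benzyloxy)-2-[4-(benzyloxy)phenyl]-4H-chromen-4-one | CN(C)/C=C/C(=O)c1c(O)cc(OCc2ccccc2)c(-c2c(OCc3ccccc3)cc(OCc3ccccc3)c3c(=O)cc(-c4ccc(OCc5ccccc5)cc4)oc23)c1OCc1ccccc1 | intermediate (not isolated)
11 | 5,7-bis(benzyloxy)-6-{5,7-bis(benzyloxy)-2-[4-(benzyloxy)phenyl]-4-oxo-4H-chromen-8-yl}-4H-chromen-4-one | O=c1ccoc2cc(OCc3ccccc3)c(-c3c(OCc4ccccc4)cc(OCc4ccccc4)c4c(=O)cc(-c5ccc(OCc6ccccc6)cc5)oc34)c(OCc3ccccc3)c12 | intermediate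
12 | 4-(benzyloxy)phenylboronic acid | OB(O)c1ccc(OCc2ccccc2)cc1 | starting material
13 | (2S)-5,7-bis(benzyloxy)-2-[4-(benzyloxy)phenyl]-6-{5,7-bis(benzyloxy)-2-[4-(benzyloxy)phenyl]-4-oxo-4H-chromen-8-yl}-2,3-dihydro-4H-chromen-4-one | O=C1C[C@@H](c2ccc(OCc3ccccc3)cc2)Oc2cc(OCc3ccccc3)c(-c3c(OCc4ccccc4)cc(OCc4ccccc4)c4c(=O)cc(-c5ccc(OCc6ccccc6)cc5)oc34)c(OCc3ccccc3)c21 | intermediate
14 | (2S)-5,7-dihydroxy-2-(4-hydroxyphenyl)-6-[5,7-dihydroxy-2-(4-hydroxyphenyl)-4-oxo-4H-chromen-8-yl]-2,3-dihydro-4H-chromen-4-one | O=C1C[C@@H](c2ccc(O)cc2)Oc2cc(O)c(-c3c(O)cc(O)c4c(=O)cc(-c5ccc(O)cc5)oc34)c(O)c21 | target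

## Step count and least certain steps

Total step count: 9. Longest linear sequence: 8 (steps 1, 2, 4, 5, 6, 7, 8, 9); step 3 is a one-step branch.

Step 4 (key step). Most likely failures are single-electron transfer from 6 to the quinone (reduction of 5 and protonation of the aryl metal), attack at the other carbonyl or addition–elimination at a benzyloxy-bearing carbon, and consumption of 6 by the pyranone carbonyl before 5 is added. The causes are that 5 is a good oxidant and that the nucleophile is di-ortho-substituted and slow. The fallback sets out from 5 and 3 and returns at 8, so it also bypasses step 5. Compound 5 is reduced (Na2S2O4, EtOAc–H2O) to 2,6-bis(benzyloxy)benzene-1,4-diol F1. The unhindered hydroxyl is silylated (TBSCl, imidazole, DMF) to 2,6-bis(benzyloxy)-4-[(tert-butyldimethylsilyl)oxy]phenol F2. The hindered hydroxyl is converted (Tf2O, pyridine, CH2Cl2) into the aryl trifluoromethanesulfonate F3. Compound 3 is taken through 6 and ZnCl2 to the arylzinc chloride F4. Negishi coupling of F4 with F3 (Pd2(dba)3, RuPhos, THF, 70 °C) gives the silyl ether F5 of 8, and Bu4NF in THF releases 8.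

Step 8. Most likely failures are slow insertion of the electron-rich 5,7-dialkoxychromone, so that protodeboronation of 12 takes over, or insufficient facial selectivity. The fallback sets out from 9 and returns at 13. Claisen–Schmidt condensation of 9 with 4-(benzyloxy)benzaldehyde (KOH, EtOH, rt) gives the 2'-hydroxychalcone F6. Cyclization (NaOAc, EtOH, reflux) gives the racemic flavanone F7. Preparative chromatography on a chiral stationary phase separates 13 from the (2R)-enantiomer F8, which can be racemized with base and recycled.

Step 6. Most likely failures are loss or migration of benzyl groups in the acidic anhydride medium, or acylation stopping at the phenol oxygen. The fallback sets out from 8 and returns at 9. Iodination ortho to the hydroxyl (NIS, CH2Cl2, 0 °C) gives the iodophenol F9. Stille coupling with tributyl(1-ethoxyvinyl)stannane (Pd(PPh3)4, toluene, 100 °C) gives the enol ether F10, and aqueous HCl in THF hydrolyses it to 9.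

Step 9. Most likely failures are over-reduction, namely saturation of C2''=C3'' or hydrogenolytic opening of the benzylic C2–O1 bond, while the last of the six benzyl groups is still being removed. The fallback sets out from 13 and returns at 14. It replaces hydrogenolysis by Lewis-acid debenzylation with BCl3 and pentamethylbenzene as cation scavenger (CH2Cl2, −78 °C) and makes no new compound.

## Further compounds

F1 | step 4 | 2,6-bis(benzyloxy)benzene-1,4-diol | Oc1cc(OCc2ccccc2)c(O)c(OCc2ccccc2)c1
F2 | step 4 | 2,6-bis(benzyloxy)-4-[(tert-butyldimethylsilyl)oxy]phenol | CC(C)(C)[Si](C)(C)Oc1cc(OCc2ccccc2)c(O)c(OCc2ccccc2)c1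
F3 | step 4 | 2,6-bis(benzyloxy)-4-[(tert-butyldimethylsilyl)oxy]phenyl trifluoromethanesulfonate | CC(C)(C)[Si](C)(C)Oc1cc(OCc2ccccc2)c(OS(=O)(=O)C(F)(F)F)c(OCc2ccccc2)c1
F4 | step 4 | {5,7-bis(benzyloxy)-2-[4-(benzyloxy)phenyl]-4-oxo-4H-chromen-8-yl}zinc chloride | Cl[Zn]c1c(OCc2ccccc2)cc(OCc2ccccc2)c2c(=O)cc(-c3ccc(OCc4ccccc4)cc3)oc12
F5 | step 4 | 5,7-bis(benzyloxy)-2-[4-(benzyloxy)phenyl]-8-{2,6-bis(benzyloxy)-4-[(tert-butyldimethylsilyl)oxy]phenyl}-4H-chromen-4-one | CC(C)(C)[Si](C)(C)Oc1cc(OCc2ccccc2)c(-c2c(OCc3ccccc3)cc(OCc3ccccc3)c3c(=O)cc(-c4ccc(OCc5ccccc5)cc4)oc23)c(OCc2ccccc2)c1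
F6 | step 8 | 8-{2,6-bis(benzyloxy)-3-[(2E)-3-(4-(benzyloxy)phenyl)prop-2-enoyl]-4-hydroxyphenyl}-5,7-bis(benzyloxy)-2-[4-(benzyloxy)phenyl]-4H-chromen-4-one | O=C(/C=C/c1ccc(OCc2ccccc2)cc1)c1c(O)cc(OCc2ccccc2)c(-c2c(OCc3ccccc3)cc(OCc3ccccc3)c3c(=O)cc(-c4ccc(OCc5ccccc5)cc4)oc23)c1OCc1ccccc1
F7 | step 8 | racemic 5,7-bis(benzyloxy)-2-[4-(benzyloxy)phenyl]-6-{5,7-bis(benzyloxy)-2-[4-(benzyloxy)phenyl]-4-oxo-4H-chromen-8-yl}-2,3-dihydro-4H-chromen-4-one | O=C1CC(c2ccc(OCc3ccccc3)cc2)Oc2cc(OCc3ccccc3)c(-c3c(OCc4ccccc4)cc(OCc4ccccc4)c4c(=O)cc(-c5ccc(OCc6ccccc6)cc5)oc34)c(OCc3ccccc3)c21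
F8 | step 8 | (2R)-5,7-bis(benzyloxy)-2-[4-(benzyloxy)phenyl]-6-{5,7-bis(benzyloxy)-2-[4-(benzyloxy)phenyl]-4-oxo-4H-chromen-8-yl}-2,3-dihydro-4H-chromen-4-one | O=C1C[C@H](c2ccc(OCc3ccccc3)cc2)Oc2cc(OCc3ccccc3)c(-c3c(OCc4ccccc4)cc(OCc4ccccc4)c4c(=O)cc(-c5ccc(OCc6ccccc6)cc5)oc34)c(OCc3ccccc3)c21
F9 | step 6 | 5,7-bis(benzyloxy)-2-[4-(benzyloxy)phenyl]-8-[2,6-bis(benzyloxy)-4-hydroxy-3-iodophenyl]-4H-chromen-4-one | Oc1cc(OCc2ccccc2)c(-c2c(OCc3ccccc3)cc(OCc3ccccc3)c3c(=O)cc(-c4ccc(OCc5ccccc5)cc4)oc23)c(OCc2ccccc2)c1I
F10 | step 6 | 5,7-bis(benzyloxy)-2-[4-(benzyloxy)phenyl]-8-[2,6-bis(benzyloxy)-3-(1-ethoxyethenyl)-4-hydroxyphenyl]-4H-chromen-4-one | C=C(OCC)c1c(O)cc(OCc2ccccc2)c(-c2c(OCc3ccccc3)cc(OCc3ccccc3)c3c(=O)cc(-c4ccc(OCc5ccccc5)cc4)oc23)c1OCc1ccccc1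
F0 | step 9 | none | none
A1 | alternative 1 | 5,7-bis(benzyloxy)-2-[4-(benzyloxy)phenyl]-8-(4,4,5,5-tetramethyl-1,3,2-dioxaborolan-2-yl)-4H-chromen-4-one | CC1(C)OB(c2c(OCc3ccccc3)cc(OCc3ccccc3)c3c(=O)cc(-c4ccc(OCc5ccccc5)cc4)oc23)OC1(C)C
A2 | alternative 1 | 5,7-bis(benzyloxy)-6-iodo-4H-chromen-4-one | O=c1ccoc2cc(OCc3ccccc3)c(I)c(OCc3ccccc3)c12
A3 | alternative 2 | (2S)-naringenin, (2S)-5,7-dihydroxy-2-(4-hydroxyphenyl)-2,3-dihydro-4H-chromen-4-one | O=C1C[C@@H](c2ccc(O)cc2)Oc2cc(O)cc(O)c21
A4 | alternative 3 | methyl 6-{5,7-bis(benzyloxy)-2-[4-(benzyloxy)phenyl]-4-oxo-4H-chromen-8-yl}-3,5-dioxohexanoate | COC(=O)CC(=O)CC(=O)Cc1c(OCc2ccccc2)cc(OCc2ccccc2)c2c(=O)cc(-c3ccc(OCc4ccccc4)cc3)oc12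
A5 | alternative 3 | 5,7-bis(benzyloxy)-2-[4-(benzyloxy)phenyl]-8-(2,4,6-trihydroxyphenyl)-4H-chromen-4-one | Oc1cc(O)c(-c2c(OCc3ccccc3)cc(OCc3ccccc3)c3c(=O)cc(-c4ccc(OCc5ccccc5)cc4)oc23)c(O)c1
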